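The 1,2-dioxane is built by a formal [3+3] annulation that joins ring carbon C5 to the quaternary peroxide carbon C6 and the distal peroxide oxygen to C3. It exploits two features of the ring: C6, flanked by O–O, a methyl group and the chain, is a latent peroxycarbenium ion, and C3 lies β to the propanoate carbonyl, so it can be the alkyl carbon of a trans-β-lactone. A silyl peroxyketal is alkylated at C6 by an alkylzinc reagent carrying that lactone; the silylperoxy oxygen then opens the lactone at C3 with inversion (6-exo-tet), unveiling the acid. The hydroperoxide arm is attached afterwards by Julia–Kocienski olefination with an epoxide-derived α-peroxy aldehyde.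

Key step: step 10

Remark: locants follow the propanoate chain: C1 ester carbon, C2 methyl-bearing carbon, C3–C6 ring carbons (C3 carries the propanoate arm, C6 the methyl group and the chain), C7–C18 chain with the methyl branch at C10 and the hydroperoxide at C14; in these locants the target is 2R,3S,6R,10R,14R.

**Lactone-bearing zinc reagent**

Step 1
Reactants: 1 3-(benzyloxy)propanal; 2 acetyl chloride
Product: 3 (4R)-4-[2-(benzyloxy)ethyl]oxetan-2-one
Conditions: O-trimethylsilylquinidine (10 mol %), LiClO4, iPr2NEt, CH2Cl2/Et2O, −78 °C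
Reagents that add atoms: none
Why: Cinchona-alkaloid/LiClO4-catalysed acyl halide–aldehyde cyclocondensation (formal ketene–aldehyde [2+2] cycloaddition), in which the chiral ammonium enolate of ketene should add to one aldehyde face and set the lactone C4 (later C3) as R, the quinine-derived catalyst giving the antipode.

Step 2
Reactants: 3 (4R)-4-[2-(benzyloxy)ethyl]oxetan-2-one
Product: 4 (3R,4R)-4-[2-(benzyloxy)ethyl]-3-methyloxetan-2-one
Conditions: LiN(iPr)2, THF, −78 °C; then MeI, −78 °C
Reagents that add atoms: iodomethane CI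
Why: β-Lactone enolate alkylation, in which the lithium enolate should be methylated anti to the C4 side chain to give the trans lactone and so fix the later C2 as R.

Step 3
Reactants: 4 (3R,4R)-4-[2-(benzyloxy)ethyl]-3-methyloxetan-2-one
Product: 5 (3R,4R)-4-(2-hydroxyethyl)-3-methyloxetan-2-one
Conditions: H2 (1 atm), Pd/C, EtOAc, 25 °C
Reagents that add atoms: none
Why: Hydrogenolysis of the benzyl ether under neutral conditions leaves the lactone and both stereocentres untouched; the alcohol is used at once to avoid translactonization.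

Step 4
Reactants: 5 (3R,4R)-4-(2-hydroxyethyl)-3-methyloxetan-2-one
Product: 6 (3R,4R)-4-(2-iodoethyl)-3-methyloxetan-2-one
Conditions: I2, PPh3, imidazole, CH2Cl2, 0 °C
Reagents that add atoms: iodine II
Why: Appel-type iodination of the primary alcohol, fast enough at 0 °C to outrun ring expansion of the hydroxy lactone.

Step 5
Reactants: 6 (3R,4R)-4-(2-iodoethyl)-3-methyloxetan-2-one
Product: 7 iodo{2-[(2R,3R)-3-methyl-4-oxooxetan-2-yl]ethyl}zinc
Conditions: Zn dust (activated with BrCH2CH2Br and Me3SiCl), LiCl, THF, 25 °C; used as solution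
Reagents that add atoms: zinc [Zn]
Why: LiCl-promoted direct insertion of zinc into a primary alkyl iodide; alkylzinc halides tolerate ester-type carbonyl groups, so the lactone should survive.

**Silyl peroxyketal**

Step 6
Reactants: 8 (S)-citronellyl bromide
Product: 9 (4S)-6-bromo-4-methylhexan-1-ol
Conditions: O3, CH2Cl2/MeOH, −78 °C; then NaBH4, −78 to 0 °C
Reagents that add atoms: ozone [O-][O+]=O
Why: Ozonolysis with reductive work-up cleaves the trisubstituted alkene to the primary alcohol without touching the bromide or the methyl-bearing stereocentre (later C10).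

Step 7
Reactants: 9 (4S)-6-bromo-4-methylhexan-1-ol
Product: 11 (6S)-8-bromo-2,6-dimethyloct-1-ene, via triflate 10 (not isolated)
Conditions: Tf2O, 2,6-lutidine, Et2O, −78 °C; then CH2=C(CH3)MgBr, CuBr·SMe2 (5 mol %), THF, −78 to −20 °C
Reagents that add atoms: trifluoromethanesulfonic anhydride O=S(=O)(OS(=O)(=O)C(F)(F)F)C(F)(F)F (atoms kept only in 10); isopropenylmagnesium bromide C=C(C)[Mg]Br
Why: Copper-catalysed Grignard cross-coupling of a primary alkyl triflate, which should react far faster than the primary bromide at low temperature.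

Step 8
Reactants: 11 (6S)-8-bromo-2,6-dimethyloct-1-ene
Product: 12 (6S)-8-bromo-2-methoxy-6-methyloctan-2-yl hydroperoxide
Conditions: O3, MeOH/CH2Cl2, NaHCO3, −78 °C
Reagents that add atoms: ozone [O-][O+]=O; methanol CO
Why: Criegee ozonolysis in methanol, in which the carbonyl oxide formed at the disubstituted carbon is trapped by methanol to give the α-methoxy hydroperoxide (both ketal epimers, of no consequence).

Step 9
Reactants: 12 (6S)-8-bromo-2-methoxy-6-methyloctan-2-yl hydroperoxide
Product: 13 {[(6S)-8-bromo-2-methoxy-6-methyloctan-2-yl]peroxy}triethylsilane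
Conditions: Et3SiCl, imidazole, DMF, 0 °C
Reagents that add atoms: chlorotriethylsilane CC[Si](Cl)(CC)CC
Why: O-Silylation of the acidic hydroperoxide gives the silyl peroxyketal, the standard precursor of peroxycarbenium ions.

**Annulation and elaboration of the ring fragment**

Step 10
Reactants: 13 {[(6S)-8-bromo-2-methoxy-6-methyloctan-2-yl]peroxy}triethylsilane; 7 iodo{2-[(2R,3R)-3-methyl-4-oxooxetan-2-yl]ethyl}zinc
Product: 16 (2R)-2-{(3S,6R)-6-[(4S)-6-bromo-4-methylhexyl]-6-methyl-1,2-dioxan-3-yl}propanoic acid, via silyl peroxide lactone 14 (not isolated), via triethylsilyl ester 15 (not isolated)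
Conditions: 7 (2 equiv, THF exchanged for CH2Cl2), Me3SiOTf (1.5 equiv), CH2Cl2, −78 °C, then −78 to 0 °C; aqueous citric acid work-up
Reagents that add atoms: none
Why: Proposed new method: Me3SiOTf ionizes the methoxy group of 13 to a peroxycarbenium ion (the intermediate of the known Lewis-acid annulations of silyl peroxyketals with alkenes and allylsilanes), which is captured at C6 by the primary alkylzinc 7, as acetal-derived oxocarbenium ions are by organozincs, to give tertiary silyl peroxide 14; the Zn(OTf)I set free and the excess Me3SiOTf then activate the β-lactone, whose alkyl C–O bond is broken by the distal silylperoxy oxygen with transfer of Et3Si to the carboxylate (15), the peroxide counterpart of Lewis-acid alkyl–oxygen opening of β-lactones and oxetanes by tethered oxygen nucleophiles. The 1,2-dioxane closes in the 6-exo-tet mode. C3 is set by SN2 inversion at the lactone C4 (4R in 7 becomes 3S), and the trans methyl group from step 2 is carried over as C2 (R) because no enolate is formed. C6 is created in the intermolecular C–C event from a planar cation whose nearest stereocentre (C10) is four bonds away, so no useful bias is expected and both C6 epimers should form; the 3,6-trans isomer 16 (both large groups equatorial) is separated after step 11. The step needs C-alkylation of the cation rather than attack of the organozinc on the O–O bond (secured by the low temperature and the strongly electrophilic carbon) and alkyl–oxygen rather than acyl–oxygen cleavage of the lactone (secured by the six-membered as against eight-membered transition state and by Lewis-acid activation). The primary bromide is inert to the alkylzinc reagent.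

Step 11
Reactants: 16 (2R)-2-{(3S,6R)-6-[(4S)-6-bromo-4-methylhexyl]-6-methyl-1,2-dioxan-3-yl}propanoic acid
Product: 17 methyl (2R)-2-{(3S,6R)-6-[(4S)-6-bromo-4-methylhexyl]-6-methyl-1,2-dioxan-3-yl}propanoate
Conditions: Me3SiCHN2, MeOH/toluene, 0 °C; chromatographic removal of the C6 epimer
Reagents that add atoms: (trimethylsilyl)diazomethane C[Si](C)(C)C=[N+]=[N-]
Why: Base-free esterification of the acid with a diazoalkane avoids retro-oxa-Michael opening of the ring, and the cis/trans ring diastereomers should be separable as methyl esters.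

Step 12
Reactants: 17 methyl (2R)-2-{(3S,6R)-6-[(4S)-6-bromo-4-methylhexyl]-6-methyl-1,2-dioxan-3-yl}propanoate
Product: 18 methyl (2R)-2-[(3S,6R)-6-methyl-6-{(4S)-4-methyl-6-[(1-phenyl-1H-tetrazol-5-yl)sulfanyl]hexyl}-1,2-dioxan-3-yl]propanoate
Conditions: 1-phenyl-1H-tetrazole-5-thiol, K2CO3, DMF, 25 °C
Reagents that add atoms: 1-phenyl-1H-tetrazole-5-thiol Sc1nnnn1-c1ccccc1
Why: SN2 displacement of the primary bromide by the soft thiolate under conditions too weakly basic to enolize the ester.

Step 13
Reactants: 18 methyl (2R)-2-[(3S,6R)-6-methyl-6-{(4S)-4-methyl-6-[(1-phenyl-1H-tetrazol-5-yl)sulfanyl]hexyl}-1,2-dioxan-3-yl]propanoate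
Product: 19 methyl (2R)-2-[(3S,6R)-6-methyl-6-{(4S)-4-methyl-6-[(1-phenyl-1H-tetrazol-5-yl)sulfonyl]hexyl}-1,2-dioxan-3-yl]propanoate
Conditions: (NH4)6Mo7O24·4H2O (10 mol %), 30% aq. H2O2, EtOH, 0 to 25 °C
Reagents that add atoms: hydrogen peroxide OO
Why: Molybdate-catalysed oxidation of the sulfide to the sulfone; the dialkyl peroxide and the ester are inert to these conditions.

**α-Peroxy aldehyde**

Step 14
Reactants: 20 geraniol
Product: 21 [(2R,3R)-3-methyl-3-(4-methylpent-3-en-1-yl)oxiran-2-yl]methanol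
Conditions: Ti(OiPr)4 (5 mol %), D-(−)-diethyl tartrate (7 mol %), tBuOOH, 4 Å molecular sieves, CH2Cl2, −20 °C
Reagents that add atoms: tert-butyl hydroperoxide CC(C)(C)OO
Why: Sharpless asymmetric epoxidation, in which the D-tartrate catalyst delivers oxygen to the allylic alkene face that gives the (2R,3R) epoxide and the remote alkene is left alone.

Step 15
Reactants: 21 [(2R,3R)-3-methyl-3-(4-methylpent-3-en-1-yl)oxiran-2-yl]methanol
Product: 22 (2R,3S)-3-hydroperoxy-3,7-dimethyloct-6-ene-1,2-diol
Conditions: H2O2 (ethereal, 10 equiv), H3PMo12O40 (2 mol %), Et2O, 0 to 25 °C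
Reagents that add atoms: hydrogen peroxide OO
Why: Acid-catalysed perhydrolysis of the epoxide at its tertiary carbon, a borderline SN2 opening that should proceed with inversion and so set the later C14.

Step 16
Reactants: 22 (2R,3S)-3-hydroperoxy-3,7-dimethyloct-6-ene-1,2-diol
Product: 24 (2S)-2-[(2-methoxypropan-2-yl)peroxy]-2,6-dimethylhept-5-enal, via hydroperoxy aldehyde 23 (not isolated)
Conditions: NaIO4, THF/pH 7 buffer, 0 °C; extraction; then CH2=C(OMe)CH3, pyridinium p-toluenesulfonate (cat.), CH2Cl2, 0 °C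
Reagents that add atoms: 2-methoxypropene COC(C)=C
Why: Malaprade glycol cleavage followed at once by acid-catalysed addition of the hydroperoxide to the enol ether (perketalization); the quaternary stereocentre is not involved.

**Coupling and completion**

Step 17
Reactants: 19 methyl (2R)-2-[(3S,6R)-6-methyl-6-{(4S)-4-methyl-6-[(1-phenyl-1H-tetrazol-5-yl)sulfonyl]hexyl}-1,2-dioxan-3-yl]propanoate; 24 (2S)-2-[(2-methoxypropan-2-yl)peroxy]-2,6-dimethylhept-5-enal
Product: 25 methyl (2R)-2-[(3S,6R)-6-{(4S,6E,8S)-8-[(2-methoxypropan-2-yl)peroxy]-4,8,12-trimethyltrideca-6,11-dien-1-yl}-6-methyl-1,2-dioxan-3-yl]propanoate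
Conditions: KN(SiMe3)2 (1.05 equiv), 1,2-dimethoxyethane, −78 °C; then 24, −78 to 25 °C
Reagents that add atoms: none
Why: Julia–Kocienski olefination of the non-enolizable α-peroxy aldehyde with the kinetically formed sulfonyl carbanion; the alkene geometry is of no consequence.

Step 18
Reactants: 25 methyl (2R)-2-[(3S,6R)-6-{(4S,6E,8S)-8-[(2-methoxypropan-2-yl)peroxy]-4,8,12-trimethyltrideca-6,11-dien-1-yl}-6-methyl-1,2-dioxan-3-yl]propanoate
Product: 26 methyl (2R)-2-[(3S,6R)-6-{(4S,8R)-8-[(2-methoxypropan-2-yl)peroxy]-4,8,12-trimethyltridec-11-en-1-yl}-6-methyl-1,2-dioxan-3-yl]propanoate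
Conditions: 2-nitrobenzenesulfonylhydrazide, Et3N, CH2Cl2, 25 °C
Reagents that add atoms: none
Why: Diimide reduction should saturate the 1,2-disubstituted alkene much faster than the trisubstituted one and does not cleave O–O bonds.

Step 19
Reactants: 26 methyl (2R)-2-[(3S,6R)-6-{(4S,8R)-8-[(2-methoxypropan-2-yl)peroxy]-4,8,12-trimethyltridec-11-en-1-yl}-6-methyl-1,2-dioxan-3-yl]propanoate
Product: 27 methyl (2R)-2-{(3S,6R)-6-[(4R,8R)-8-hydroperoxy-4,8,12-trimethyltridec-11-en-1-yl]-6-methyl-1,2-dioxan-3-yl}propanoate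
Conditions: AcOH/THF/H2O (4:2:1), 25 °C
Reagents that add atoms: none
Why: Mild acid hydrolysis of the peroxyketal frees the tertiary hydroperoxide without affecting the dialkyl peroxide ring, the ester or the alkene.

**Compound list**

1 | 3-(benzyloxy)propanal | O=CCCOCc1ccccc1 | starting material
2 | acetyl chloride | CC(Cl)=O | starting material
3 | (4R)-4-[2-(benzyloxy)ethyl]oxetan-2-one | O=C1C[C@@H](CCOCc2ccccc2)O1 | intermediate
4 | (3R,4R)-4-[2-(benzyloxy)ethyl]-3-methyloxetan-2-one | C[C@@H]1[C@@H](CCOCc2ccccc2)OC1=O | intermediate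
5 | (3R,4R)-4-(2-hydroxyethyl)-3-methyloxetan-2-one | C[C@@H]1[C@@H](CCO)OC1=O | intermediate
6 | (3R,4R)-4-(2-iodoethyl)-3-methyloxetan-2-one | C[C@@H]1[C@@H](CCI)OC1=O | intermediate
7 | iodo{2-[(2R,3R)-3-methyl-4-oxooxetan-2-yl]ethyl}zinc | C[C@@H]1[C@@H](CC[Zn]I)OC1=O | intermediate
8 | (S)-citronellyl bromide, (6S)-8-bromo-2,6-dimethyloct-2-ene | CC(C)=CCC[C@H](C)CCBr | starting material
9 | (4S)-6-bromo-4-methylhexan-1-ol | OCCC[C@H](C)CCBr | intermediate
10 | (4S)-6-bromo-4-methylhexyl trifluoromethanesulfonate | O=S(=O)(OCCC[C@H](C)CCBr)C(F)(F)F | intermediate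
11 | (6S)-8-bromo-2,6-dimethyloct-1-ene | C=C(C)CCC[C@H](C)CCBr | intermediate
12 | (6S)-8-bromo-2-methoxy-6-methyloctan-2-yl hydroperoxide (both C2 epimers) | COC(C)(OO)CCC[C@H](C)CCBr | intermediate
13 | {[(6S)-8-bromo-2-methoxy-6-methyloctan-2-yl]peroxy}triethylsilane (both C2 epimers) | COC(C)(OO[Si](CC)(CC)CC)CCC[C@H](C)CCBr | intermediate
14 | (3R,4R)-4-{(3R,7S)-9-bromo-3,7-dimethyl-3-[(triethylsilyl)peroxy]nonyl}-3-methyloxetan-2-one | C[C@@H]1[C@@H](CC[C@@](C)(CCC[C@H](C)CCBr)OO[Si](CC)(CC)CC)OC1=O | intermediate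
15 | triethylsilyl (2R)-2-{(3S,6R)-6-[(4S)-6-bromo-4-methylhexyl]-6-methyl-1,2-dioxan-3-yl}propanoate | CC[Si](CC)(CC)OC(=O)[C@H](C)[C@@H]1CC[C@@](C)(CCC[C@H](C)CCBr)OO1 | intermediate
16 | (2R)-2-{(3S,6R)-6-[(4S)-6-bromo-4-methylhexyl]-6-methyl-1,2-dioxan-3-yl}propanoic acid | OC(=O)[C@H](C)[C@@H]1CC[C@@](C)(CCC[C@H](C)CCBr)OO1 | intermediate
17 | methyl (2R)-2-{(3S,6R)-6-[(4S)-6-bromo-4-methylhexyl]-6-methyl-1,2-dioxan-3-yl}propanoate | COC(=O)[C@H](C)[C@@H]1CC[C@@](C)(CCC[C@H](C)CCBr)OO1 | intermediate
18 | methyl (2R)-2-[(3S,6R)-6-methyl-6-{(4S)-4-methyl-6-[(1-phenyl-1H-tetrazol-5-yl)sulfanyl]hexyl}-1,2-dioxan-3-yl]propanoate | COC(=O)[C@H](C)[C@@H]1CC[C@@](C)(CCC[C@H](C)CCSc2nnnn2-c2ccccc2)OO1 | intermediate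
19 | methyl (2R)-2-[(3S,6R)-6-methyl-6-{(4S)-4-methyl-6-[(1-phenyl-1H-tetrazol-5-yl)sulfonyl]hexyl}-1,2-dioxan-3-yl]propanoate | COC(=O)[C@H](C)[C@@H]1CC[C@@](C)(CCC[C@H](C)CCS(=O)(=O)c2nnnn2-c2ccccc2)OO1 | intermediate
20 | geraniol | CC(C)=CCC/C(C)=C/CO | starting material
21 | [(2R,3R)-3-methyl-3-(4-methylpent-3-en-1-yl)oxiran-2-yl]methanol | OC[C@@H]1[C@@](C)(CCC=C(C)C)O1 | intermediate
22 | (2R,3S)-3-hydroperoxy-3,7-dimethyloct-6-ene-1,2-diol | OC[C@@H](O)[C@](C)(CCC=C(C)C)OO | intermediate
23 | (2S)-2-hydroperoxy-2,6-dimethylhept-5-enal | O=C[C@](C)(CCC=C(C)C)OO | intermediate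
24 | (2S)-2-[(2-methoxypropan-2-yl)peroxy]-2,6-dimethylhept-5-enal | O=C[C@](C)(CCC=C(C)C)OOC(C)(C)OC | intermediate
25 | methyl (2R)-2-[(3S,6R)-6-{(4S,6E,8S)-8-[(2-methoxypropan-2-yl)peroxy]-4,8,12-trimethyltrideca-6,11-dien-1-yl}-6-methyl-1,2-dioxan-3-yl]propanoate | COC(=O)[C@H](C)[C@@H]1CC[C@@](C)(CCC[C@H](C)C/C=C/[C@](C)(CCC=C(C)C)OOC(C)(C)OC)OO1 | intermediate
26 | methyl (2R)-2-[(3S,6R)-6-{(4S,8R)-8-[(2-methoxypropan-2-yl)peroxy]-4,8,12-trimethyltridec-11-en-1-yl}-6-methyl-1,2-dioxan-3-yl]propanoate | COC(=O)[C@H](C)[C@@H]1CC[C@@](C)(CCC[C@H](C)CCC[C@](C)(CCC=C(C)C)OOC(C)(C)OC)OO1 | intermediate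
27 | methyl (2R)-2-{(3S,6R)-6-[(4R,8R)-8-hydroperoxy-4,8,12-trimethyltridec-11-en-1-yl]-6-methyl-1,2-dioxan-3-yl}propanoate | COC(=O)[C@H](C)[C@@H]1CC[C@@](C)(CCC[C@H](C)CCC[C@](C)(CCC=C(C)C)OO)OO1 | target

Total step count: 19.
Longest linear sequence: 12 steps (1 to 27 through steps 1–5, 10–13 and 17–19).

**Steps most likely to fail**

Step 10 (Proposed new method). The organozinc may cleave the O–O bond reductively instead of alkylating the peroxycarbenium carbon. The silyl peroxide may also fail to open the lactone, so that the sequence stalls at the open-chain stage. The C6 face is not discriminated, so half of the material is expected to be lost as the C6 epimer. The fallback uses known chemistry, sets out from 9 (through its triflate 10) and returns at 17. 2,3-Dibromopropene and allylmagnesium bromide give 2-bromohexa-1,5-diene F1, and magnesium turnings in THF convert it into (hexa-1,5-dien-2-yl)magnesium bromide F2. This Grignard reagent is coupled with triflate 10 under CuBr·SMe2 catalysis to give the bromo diene F3. Cross-metathesis of its monosubstituted alkene with methyl methacrylate (second-generation Grubbs catalyst) gives the enoate F4. Isayama–Mukaiyama hydroperoxysilylation of the 1,1-disubstituted alkene (Co(acac)2, O2, Et3SiH), which should react much faster than the trisubstituted enoate, gives the tertiary silyl peroxide F5. Desilylation with HF·pyridine gives the hydroperoxide F6. Et2NH in CF3CH2OH then closes the ring by intramolecular oxa-Michael addition, and 17 is separated from its stereoisomers. This fallback gives up the control of C2 and C3.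

Step 16. The unprotected α-hydroperoxy aldehyde may fragment before it is perketalized, by closure to a dioxetane hemiacetal and C–C cleavage to the methyl ketone. The fallback sets out from 22 and returns at 24. Phenylboronic acid with MgSO4 ties the 1,2-diol as the cyclic boronate F7. 2-Methoxypropene and pyridinium p-toluenesulfonate convert the hydroperoxide into the peroxyketal boronate F8. NaIO4 in THF/pH 7 buffer then hydrolyses the boronate and cleaves the diol, so that the aldehyde appears only when the peroxide is already masked.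

Step 17. The base or the sulfonyl carbanion may deprotonate the ester α-carbon, which is followed by β-elimination of the ring peroxide (retro-oxa-Michael opening); the carbanion may also attack the O–O bond. The fallback sets out from 19 and returns at 26. LiOH in THF/H2O at 0 °C saponifies 19 to the sulfone acid F9, whose carboxylate cannot be enolized under the olefination conditions. Its dianion (2.2 equiv KN(SiMe3)2) is olefinated with 24 to give the dienoic acid F10. Diimide reduction gives the saturated acid F11, and Me3SiCHN2 gives 26.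

**Further compounds**

F1 | step 10 | 2-bromohexa-1,5-diene | C=CCCC(Br)=C
F2 | step 10 | (hexa-1,5-dien-2-yl)magnesium bromide | C=CCCC(=C)[Mg]Br
F3 | step 10 | (9S)-11-bromo-9-methyl-5-methylideneundec-1-ene | C=CCCC(=C)CCC[C@H](C)CCBr
F4 | step 10 | methyl (2E,10S)-12-bromo-2,10-dimethyl-6-methylidenedodec-2-enoate | COC(=O)/C(C)=C/CCC(=C)CCC[C@H](C)CCBr
F5 | step 10 | methyl (2E,10S)-12-bromo-2,6,10-trimethyl-6-[(triethylsilyl)peroxy]dodec-2-enoate (both C6 epimers) | COC(=O)/C(C)=C/CCC(C)(OO[Si](CC)(CC)CC)CCC[C@H](C)CCBr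
F6 | step 10 | methyl (2E,10S)-12-bromo-6-hydroperoxy-2,6,10-trimethyldodec-2-enoate (both C6 epimers) | COC(=O)/C(C)=C/CCC(C)(OO)CCC[C@H](C)CCBr
F7 | step 16 | (4R)-4-[(2S)-2-hydroperoxy-6-methylhept-5-en-2-yl]-2-phenyl-1,3,2-dioxaborolane | B1(c2ccccc2)OC[C@@H](O1)[C@](C)(CCC=C(C)C)OO
F8 | step 16 | (4R)-4-{(2S)-2-[(2-methoxypropan-2-yl)peroxy]-6-methylhept-5-en-2-yl}-2-phenyl-1,3,2-dioxaborolane | B1(c2ccccc2)OC[C@@H](O1)[C@](C)(CCC=C(C)C)OOC(C)(C)OC
F9 | step 17 | (2R)-2-[(3S,6R)-6-methyl-6-{(4S)-4-methyl-6-[(1-phenyl-1H-tetrazol-5-yl)sulfonyl]hexyl}-1,2-dioxan-3-yl]propanoic acid | OC(=O)[C@H](C)[C@@H]1CC[C@@](C)(CCC[C@H](C)CCS(=O)(=O)c2nnnn2-c2ccccc2)OO1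
F10 | step 17 | (2R)-2-[(3S,6R)-6-{(4S,6E,8S)-8-[(2-methoxypropan-2-yl)peroxy]-4,8,12-trimethyltrideca-6,11-dien-1-yl}-6-methyl-1,2-dioxan-3-yl]propanoic acid | OC(=O)[C@H](C)[C@@H]1CC[C@@](C)(CCC[C@H](C)C/C=C/[C@](C)(CCC=C(C)C)OOC(C)(C)OC)OO1
F11 | step 17 | (2R)-2-[(3S,6R)-6-{(4S,8R)-8-[(2-methoxypropan-2-yl)peroxy]-4,8,12-trimethyltridec-11-en-1-yl}-6-methyl-1,2-dioxan-3-yl]propanoic acid | OC(=O)[C@H](C)[C@@H]1CC[C@@](C)(CCC[C@H](C)CCC[C@](C)(CCC=C(C)C)OOC(C)(C)OC)OO1
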